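**Plan**

Labels: cyclohexene C1 (methyl-bearing)=C2, C3 (carries ring A, the resorcinol ring of the chalcone), C4 (carries the ketone carbon C7), C5 (carries the 2,4-dihydroxyphenyl ring), C6.
Cuts, in retrosynthetic order: six MOM ethers; the C1=C2 alkene and the ring A 2-hydroxyl back to a bridging O–C1 ether with silicon on C2; the chalcone C=C (Claisen–Schmidt); C7=O back to the carbinol; then C2–C3 together with O–C1 (ortho-quinone methide plus tethered (Z)-vinylsilane); C3–C4 (aldol); C5–aryl (conjugate addition); the enone C=C (cross-metathesis); C6–vinyl (allylic coupling).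
Forward: the chain 7 → 13 → 17 → 22 → 23 is joined first; step 17 closes the carbocycle and a temporary pyran ring at once (25); oxidation and chalcone formation follow on the bridged scaffold; fluoride then opens the pyran ring and releases the C1=C2 alkene (30); deprotection gives 31.
Stereochemistry: C5 from the rhodium/(R)-BINAP addition; C4 from C5 in the aldol step; C3 in step 17, where the O–C1 bridge forces ring A axial and the C4 and C5 groups equatorial; the alkene position from the anti arrangement of C2–Si and C1–O.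
Enabling feature: ring A has a hydroxyl ortho to its bond to C3, so C3 can become the exocyclic carbon of an ortho-quinone methide, and C1, one atom beyond C2, is a methyl-substituted alkene carbon that can accept the quinone methide oxygen; silicon on C2 steers both the cycloaddition and the later ring opening.

Key step: step 17

Remark: the BINAP enantiomer in step 11 is assigned from the accepted enantioface model for rhodium/BINAP additions to (E)-enones; should the sense prove opposite, (S)-BINAP is used instead.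

**Route**

Step 1
Reactants: 1 prop-2-yn-1-ol
Product: 3 (Z)-3-iodo-2-methylprop-2-en-1-ol, via vinylmagnesium alkoxide 2 (not isolated)
Conditions: MeMgBr (2.2 equiv), CuI (10 mol %), THF, −10 °C → rt; then I2, −78 → 0 °C; H2O
Reagents that add atoms: methylmagnesium bromide C[Mg]Br; iodine II
Why: Copper-catalysed anti-carbomagnesiation of the propargylic alkoxide places magnesium cis to the CH2O group in a five-membered chelate, and iodinolysis with retention gives the (Z)-iodide.

Step 2
Reactants: 3 (Z)-3-iodo-2-methylprop-2-en-1-ol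
Product: 5 (Z)-2-methyl-3-(trimethylsilyl)prop-2-en-1-ol, via trimethylsilyl ether 4 (not isolated)
Conditions: Me3SiCl, Et3N, Et2O, 0 °C, filtration; then t-BuLi (2.1 equiv), THF, −78 → 0 °C; H2O
Reagents that add atoms: chlorotrimethylsilane C[Si](C)(C)Cl
Why: After O-silylation, iodine–lithium exchange lets the silyl group move from oxygen to the cis vinyl carbon (retro-[1,4]-Brook rearrangement), so the (Z) geometry of 3 is carried into the vinylsilane.

Step 3
Reactants: 5 (Z)-2-methyl-3-(trimethylsilyl)prop-2-en-1-ol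
Product: 6 (Z)-(3-bromo-2-methylprop-1-en-1-yl)trimethylsilane
Conditions: CBr4, PPh3, CH2Cl2, 0 °C
Reagents that add atoms: tetrabromomethane BrC(Br)(Br)Br
Why: Appel bromination of a primary allylic alcohol should leave the trisubstituted vinylsilane untouched.

Step 4
Reactants: 6 (Z)-(3-bromo-2-methylprop-1-en-1-yl)trimethylsilane
Product: 7 (Z)-trimethyl(2-methylpenta-1,4-dien-1-yl)silane
Conditions: CH2=CHMgBr, Li2CuCl4 (3 mol %), THF, −40 → 0 °C
Reagents that add atoms: vinylmagnesium bromide C=C[Mg]Br
Why: Copper-catalysed Grignard coupling of a primary allylic bromide should occur at the unhindered CH2 terminus (SN2 mode) and not at the silyl-bearing carbon, giving the skipped diene with the (Z)-vinylsilane intact.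

Step 5
Reactants: 8 1-(2,4-dihydroxyphenyl)ethan-1-one; 9 3-methylbut-2-enal
Product: 10 1-(5-hydroxy-2,2-dimethyl-2H-chromen-6-yl)ethan-1-one
Conditions: pyridine, 140 °C, sealed tube
Reagents that add atoms: none
Why: Pyridine-mediated chromenylation (condensation at the carbon between the two hydroxyls, then oxa-6π electrocyclisation through the non-chelated 4-hydroxyl) is the standard route to angular 2,2-dimethylchromenes from 2,4-dihydroxyaryl ketones.

Step 6
Reactants: 10 1-(5-hydroxy-2,2-dimethyl-2H-chromen-6-yl)ethan-1-one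
Product: 11 1-[5-(methoxymethoxy)-2,2-dimethyl-2H-chromen-6-yl]ethan-1-one
Conditions: NaH, MOMCl, DMF, 0 °C → rt
Reagents that add atoms: chloromethyl methyl ether COCCl
Why: Williamson-type O-alkylation of the chelated phenoxide masks the phenol that would otherwise add to the enone of step 7 and could form a second quinone methide at C7 in step 17.

Step 7
Reactants: 11 1-[5-(methoxymethoxy)-2,2-dimethyl-2H-chromen-6-yl]ethan-1-one
Product: 12 1-[5-(methoxymethoxy)-2,2-dimethyl-2H-chromen-6-yl]prop-2-en-1-one
Conditions: (CH2O)n, i-Pr2NH2+ CF3CO2− (1 equiv), THF, reflux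
Reagents that add atoms: paraformaldehyde (as formaldehyde) C=O
Why: Mannich-type α-methylenation of an aryl methyl ketone with formaldehyde and a secondary ammonium salt gives the aryl vinyl ketone in one operation.

Step 8
Reactants: 7 (Z)-trimethyl(2-methylpenta-1,4-dien-1-yl)silane; 12 1-[5-(methoxymethoxy)-2,2-dimethyl-2H-chromen-6-yl]prop-2-en-1-one
Product: 13 (2E,5Z)-1-[5-(methoxymethoxy)-2,2-dimethyl-2H-chromen-6-yl]-5-methyl-6-(trimethylsilyl)hexa-2,5-dien-1-one
Conditions: RuCl2(SIMes)(=CH–C6H4-2-O-i-Pr) (second-generation Hoveyda–Grubbs catalyst, 5 mol %), 1,4-benzoquinone (10 mol %), 7 (2 equiv), CH2Cl2, 40 °C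
Reagents that add atoms: none
Why: Olefin cross-metathesis between a terminal alkene and an aryl vinyl ketone should give the (E)-enone, the trisubstituted vinylsilane and the chromene alkene being too hindered to take part.

Step 9
Reactants: 14 4-bromobenzene-1,3-diol
Product: 15 1-bromo-2,4-bis(methoxymethoxy)benzene
Conditions: MOMCl, i-Pr2NEt, CH2Cl2, 0 °C → rt
Reagents that add atoms: chloromethyl methyl ether COCCl
Why: Standard O-alkylation of both phenols.

Step 10
Reactants: 15 1-bromo-2,4-bis(methoxymethoxy)benzene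
Product: 16 [2,4-bis(methoxymethoxy)phenyl]boronic acid
Conditions: n-BuLi, THF, −78 °C; B(O-i-Pr)3, −78 °C → rt; cold 1 M HCl
Reagents that add atoms: triisopropyl borate CC(C)OB(OC(C)C)OC(C)C; water O
Why: Bromine–lithium exchange, borylation and hydrolysis is the standard access to ortho-alkoxy arylboronic acids.

Step 11
Reactants: 13 the (2E,5Z)-dienone; 16 [2,4-bis(methoxymethoxy)phenyl]boronic acid
Product: 17 (3S,5Z)-3-[2,4-bis(methoxymethoxy)phenyl]-1-[5-(methoxymethoxy)-2,2-dimethyl-2H-chromen-6-yl]-5-methyl-6-(trimethylsilyl)hex-5-en-1-one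
Conditions: [Rh(OH)((R)-BINAP)]2 (3 mol % Rh), 16 (3 equiv), dioxane/H2O 10:1, 35 °C
Reagents that add atoms: none
Why: Rhodium-catalysed asymmetric 1,4-addition of an arylboronic acid to an (E)-enone (Hayashi–Miyaura reaction), in which the (R)-BINAP–rhodium aryl is expected to add to the α-re face and so set the S configuration at C5.

Step 12
Reactants: 8 1-(2,4-dihydroxyphenyl)ethan-1-one
Product: 18 1-[2-hydroxy-4-(methoxymethoxy)phenyl]ethan-1-one
Conditions: MOMCl, K2CO3, acetone, rt
Reagents that add atoms: chloromethyl methyl ether COCCl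
Why: The 4-hydroxyl is alkylated selectively because the 2-hydroxyl is hydrogen-bonded to the ketone.

Step 13
Reactants: 18 1-[2-hydroxy-4-(methoxymethoxy)phenyl]ethan-1-one
Product: 19 3-acetyl-2-hydroxy-6-(methoxymethoxy)benzaldehyde
Conditions: MgCl2, Et3N, (CH2O)n, MeCN, reflux; cold 1 M HCl work-up
Reagents that add atoms: paraformaldehyde (as formaldehyde) C=O
Why: Magnesium-mediated ortho-formylation of a phenol (Casnati–Skattebøl reaction) delivers formaldehyde within the magnesium phenoxide to the only free ortho position, the carbon between the two oxygens.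

Step 14
Reactants: 19 3-acetyl-2-hydroxy-6-(methoxymethoxy)benzaldehyde
Product: 20 3-acetyl-2-[(tert-butyldimethylsilyl)oxy]-6-(methoxymethoxy)benzaldehyde
Conditions: t-BuMe2SiOTf, 2,6-lutidine, CH2Cl2, −78 → 0 °C
Reagents that add atoms: tert-butyldimethylsilyl triflate CC(C)(C)[Si](C)(C)OS(=O)(=O)C(F)(F)F
Why: Silylation with the reactive triflate converts the doubly hydrogen-bonded phenol into a fluoride-labile ether, the trigger for step 17.

Step 15
Reactants: 17 the (3S)-ketone; 20 the silylated aldehyde
Product: 22 (2R,3S,5Z)-2-[(R)-{3-acetyl-2-[(tert-butyldimethylsilyl)oxy]-6-(methoxymethoxy)phenyl}(hydroxy)methyl]-3-[2,4-bis(methoxymethoxy)phenyl]-1-[5-(methoxymethoxy)-2,2-dimethyl-2H-chromen-6-yl]-5-methyl-6-(trimethylsilyl)hex-5-en-1-one, via (Z)-dibutylboron enolate 21 (not isolated)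
Conditions: n-Bu2BOTf, i-Pr2NEt, CH2Cl2, −78 → 0 °C; 20, −78 → −20 °C; MeOH, pH 7 buffer, H2O2, 0 °C
Reagents that add atoms: none
Why: Boron-mediated aldol addition through the (Z)-enolate and a chair (Zimmerman–Traxler) transition state should give the 3,4-syn adduct, the C5 centre directing the aldehyde anti to its aryl group with H5 eclipsing the enolate (allylic 1,3-strain) to set C4, while the C3 configuration is of no consequence because C3 becomes trigonal in step 17.

Step 16
Reactants: 22 the aldol adduct
Product: 23 (1R,2S,3R)-1-{3-acetyl-2-[(tert-butyldimethylsilyl)oxy]-6-(methoxymethoxy)phenyl}-2-[(1S,3Z)-1-[2,4-bis(methoxymethoxy)phenyl]-3-methyl-4-(trimethylsilyl)but-3-en-1-yl]-3-hydroxy-3-[5-(methoxymethoxy)-2,2-dimethyl-2H-chromen-6-yl]propyl acetate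
Conditions: MeCHO (8 equiv), SmI2 (30 mol %), THF, −10 °C
Reagents that add atoms: acetaldehyde CC=O
Why: Evans–Tishchenko reduction, in which the samarium-bound hemiacetal at the C3 hydroxyl delivers hydride intramolecularly to the C7 ketone, should give the 1,3-anti carbinol and leave the acetate on the C3 oxygen, the one that must leave in step 17.

Step 17
Reactants: 23 the anti hydroxy acetate
Product: 25 1-[(2S,4S,5R,6S,11S)-4-[2,4-bis(methoxymethoxy)phenyl]-5-{(R)-hydroxy[5-(methoxymethoxy)-2,2-dimethyl-2H-chromen-6-yl]methyl}-7-(methoxymethoxy)-2-methyl-11-(trimethylsilyl)-3,4,5,6-tetrahydro-2H-2,6-methano-1-benzoxocin-10-yl]ethan-1-one, via ortho-quinone methide 24 (not isolated)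
Conditions: CsF (1.2 equiv), 18-crown-6 (0.2 equiv), MeCN/toluene 1:4, 0.005 M, 25 °C then 80 °C
Reagents that add atoms: none
Why: Proposed new method: fluoride frees the ring A phenoxide, which expels the benzylic acetate to give ortho-quinone methide 24, and its O=C–C=C3 unit adds to the tethered vinylsilane in an inverse-electron-demand hetero-Diels–Alder reaction in which the silicon-bearing C2 bonds to C3 and the oxygen to C1, the polarity that leaves developing positive charge on the tertiary, β-silyl-stabilised C1. The closest known reaction type is the intramolecular ortho-quinone methide/alkene [4+2] cycloaddition used for fused chromans (and, for the C–C bond alone, the vinylsilane-terminated cation cyclisation); the bridged mode with a vinylsilane as the 2π partner has not been shown. The carbocycle C1–C6 closes through the C2–C3 bond with both alkene carbons inside the new ring (endo mode), and the pyran ring closes through the O–C1 bond, the two rings sharing C1–C2–C3 as in a bicyclo[3.3.1]nonane. C3 is controlled by the bridge: the oxygen can reach C1 only if ring A is axial on the forming chair, and the chair that keeps the C4 and C5 substituents equatorial places ring A cis to the C4 side chain and trans to the C5 aryl group; C1 and C2 follow from suprafacial addition to the (Z)-alkene, which also sets C2–Si antiperiplanar to C1–O. The step needs C2 and not C1 to bond to C3, and needs cycloaddition to outrun the [1,5]-hydrogen shift of 24 to a 2-vinylphenol; the first is secured by the methyl group and the silicon on the alkene (bonding through C1 would build charge α to silicon and a quaternary centre), the second by keeping C7 at the carbinol level so that H4 is not acidic and by the reversible return of acetate, which stores 24 at low concentration.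

Step 18
Reactants: 25 the bridged carbinol
Product: 26 1-[(2S,4S,5R,6S,11S)-4-[2,4-bis(methoxymethoxy)phenyl]-5-[5-(methoxymethoxy)-2,2-dimethyl-2H-chromene-6-carbonyl]-7-(methoxymethoxy)-2-methyl-11-(trimethylsilyl)-3,4,5,6-tetrahydro-2H-2,6-methano-1-benzoxocin-10-yl]ethan-1-one
Conditions: Dess–Martin periodinane, CH2Cl2, 0 °C → rt
Reagents that add atoms: none
Why: Dess–Martin oxidation of the secondary benzylic alcohol gives the aryl ketone, and C4 should be safe because in the bridged framework the acyl group sits equatorial, the thermodynamically preferred position.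

Step 19
Reactants: 27 2,4-dihydroxybenzaldehyde
Product: 28 2,4-bis(methoxymethoxy)benzaldehyde
Conditions: MOMCl, i-Pr2NEt, CH2Cl2, 0 → 40 °C
Reagents that add atoms: chloromethyl methyl ether COCCl
Why: Standard O-alkylation of both phenols.

Step 20
Reactants: 26 the bridged diketone; 28 2,4-bis(methoxymethoxy)benzaldehyde
Product: 29 (2E)-3-[2,4-bis(methoxymethoxy)phenyl]-1-[(2S,4S,5R,6S,11S)-4-[2,4-bis(methoxymethoxy)phenyl]-5-[5-(methoxymethoxy)-2,2-dimethyl-2H-chromene-6-carbonyl]-7-(methoxymethoxy)-2-methyl-11-(trimethylsilyl)-3,4,5,6-tetrahydro-2H-2,6-methano-1-benzoxocin-10-yl]prop-2-en-1-one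
Conditions: KOH, EtOH/THF, rt
Reagents that add atoms: none
Why: Claisen–Schmidt condensation of the methyl ketone with the aldehyde should give the (E)-chalcone, the other ketone having only a hindered tertiary α-hydrogen and being unable to condense.

Step 21
Reactants: 29 the bridged chalcone
Product: 30 (2E)-3-[2,4-bis(methoxymethoxy)phenyl]-1-{3-[(1S,5S,6R)-5-[2,4-bis(methoxymethoxy)phenyl]-6-[5-(methoxymethoxy)-2,2-dimethyl-2H-chromene-6-carbonyl]-3-methylcyclohex-2-en-1-yl]-2-hydroxy-4-(methoxymethoxy)phenyl}prop-2-en-1-one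
Conditions: n-Bu4NF (3 equiv), AcOH (3 equiv), THF, 40 °C
Reagents that add atoms: none
Why: Fluoride attack at silicon with loss of the antiperiplanar aryloxide (Peterson-type anti β-elimination, as in the cleavage of 2-(trimethylsilyl)ethyl aryl ethers) should open the pyran ring and place the double bond between C1 and C2 only, acetic acid buffering the phenoxide.

Step 22
Reactants: 30 the hexakis(methoxymethyl) ether
Product: 31 (2E)-1-{3-[(1S,5S,6R)-5-(2,4-dihydroxyphenyl)-6-(5-hydroxy-2,2-dimethyl-2H-chromene-6-carbonyl)-3-methylcyclohex-2-en-1-yl]-2,4-dihydroxyphenyl}-3-(2,4-dihydroxyphenyl)prop-2-en-1-one (CNP0115975.1)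
Conditions: Me3SiOTf, 2,2'-bipyridyl, MeCN, 0 °C → rt; then H2O
Reagents that add atoms: none
Why: Aromatic methoxymethyl ethers are exchanged by the silyl triflate/2,2'-bipyridyl pair for trimethylsilyl ethers that hydrolyse on work-up, non-protic conditions chosen to avoid acid-promoted ketalisation or cyclisation of the phenols onto the ketone and the alkene.

**Compound list**

1 | prop-2-yn-1-ol | OCC#C | starting material
2 | (Z)-vinylmagnesium alkoxide from carbomagnesiation of 1 | Br[Mg]OC/C(C)=C\[Mg]Br | intermediate (not isolated)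
3 | (Z)-3-iodo-2-methylprop-2-en-1-ol | OC/C(C)=C\I | intermediate
4 | (Z)-[(3-iodo-2-methylprop-2-en-1-yl)oxy]trimethylsilane | C[Si](C)(C)OC/C(C)=C\I | intermediate (not isolated)
5 | (Z)-2-methyl-3-(trimethylsilyl)prop-2-en-1-ol | OC/C(C)=C\[Si](C)(C)C | intermediate
6 | (Z)-(3-bromo-2-methylprop-1-en-1-yl)trimethylsilane | BrC/C(C)=C\[Si](C)(C)C | intermediate
7 | (Z)-trimethyl(2-methylpenta-1,4-dien-1-yl)silane | C=CC/C(C)=C\[Si](C)(C)C | intermediate
8 | 1-(2,4-dihydroxyphenyl)ethan-1-one | CC(=O)c1ccc(O)cc1O | starting material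
9 | 3-methylbut-2-enal | CC(C)=CC=O | starting material
10 | 1-(5-hydroxy-2,2-dimethyl-2H-chromen-6-yl)ethan-1-one | CC(=O)c1ccc2OC(C)(C)C=Cc2c1O | intermediate
11 | 1-[5-(methoxymethoxy)-2,2-dimethyl-2H-chromen-6-yl]ethan-1-one | CC(=O)c1ccc2OC(C)(C)C=Cc2c1OCOC | intermediate
12 | 1-[5-(methoxymethoxy)-2,2-dimethyl-2H-chromen-6-yl]prop-2-en-1-one | C=CC(=O)c1ccc2OC(C)(C)C=Cc2c1OCOC | intermediate
13 | (2E,5Z)-1-[5-(methoxymethoxy)-2,2-dimethyl-2H-chromen-6-yl]-5-methyl-6-(trimethylsilyl)hexa-2,5-dien-1-one | C[Si](C)(C)/C=C(C)\C/C=C/C(=O)c1ccc2OC(C)(C)C=Cc2c1OCOC | intermediate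
14 | 4-bromobenzene-1,3-diol | Oc1ccc(Br)c(O)c1 | starting material
15 | 1-bromo-2,4-bis(methoxymethoxy)benzene | COCOc1ccc(Br)c(OCOC)c1 | intermediate
16 | [2,4-bis(methoxymethoxy)phenyl]boronic acid | COCOc1ccc(B(O)O)c(OCOC)c1 | intermediate
17 | (3S,5Z)-3-[2,4-bis(methoxymethoxy)phenyl]-1-[5-(methoxymethoxy)-2,2-dimethyl-2H-chromen-6-yl]-5-methyl-6-(trimethylsilyl)hex-5-en-1-one | C[Si](C)(C)/C=C(C)\C[C@H](c1ccc(OCOC)cc1OCOC)CC(=O)c1ccc2OC(C)(C)C=Cc2c1OCOC | intermediate
18 | 1-[2-hydroxy-4-(methoxymethoxy)phenyl]ethan-1-one | CC(=O)c1ccc(OCOC)cc1O | intermediate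
19 | 3-acetyl-2-hydroxy-6-(methoxymethoxy)benzaldehyde | CC(=O)c1ccc(OCOC)c(C=O)c1O | intermediate
20 | 3-acetyl-2-[(tert-butyldimethylsilyl)oxy]-6-(methoxymethoxy)benzaldehyde | CC(=O)c1ccc(OCOC)c(C=O)c1O[Si](C)(C)C(C)(C)C | intermediate
21 | (Z)-dibutylboron enolate of 17 | C[Si](C)(C)/C=C(C)\C[C@H](c1ccc(OCOC)cc1OCOC)/C=C(\OB(CCCC)CCCC)c1ccc2OC(C)(C)C=Cc2c1OCOC | intermediate (not isolated)
22 | syn-aldol adduct (C3 R, C4 R, C5 S), named in step 15 | C[Si](C)(C)/C=C(C)\C[C@H](c1ccc(OCOC)cc1OCOC)[C@H]([C@@H](O)c1c(O[Si](C)(C)C(C)(C)C)c(C(C)=O)ccc1OCOC)C(=O)c1ccc2OC(C)(C)C=Cc2c1OCOC | intermediate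
23 | 1,3-anti hydroxy acetate (C3 R, C4 S, C5 S, C7 R), named in step 16 | C[Si](C)(C)/C=C(C)\C[C@H](c1ccc(OCOC)cc1OCOC)[C@H]([C@@H](OC(C)=O)c1c(O[Si](C)(C)C(C)(C)C)c(C(C)=O)ccc1OCOC)[C@@H](O)c1ccc2OC(C)(C)C=Cc2c1OCOC | intermediate
24 | (Z)-ortho-quinone methide (6-acetyl-3-(methoxymethoxy)-6-methylidene-type cyclohexa-2,4-dienone carrying the C4–C7 chain on the exocyclic carbon C3) | C[Si](C)(C)/C=C(C)\C[C@H](c1ccc(OCOC)cc1OCOC)[C@H](/C=C1\C(=O)C(C(C)=O)=CC=C1OCOC)[C@@H](O)c1ccc2OC(C)(C)C=Cc2c1OCOC | intermediate (not isolated)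
25 | bridged silyl chroman carbinol (C1 S, C2 S, C3 S, C4 R, C5 S, C7 R), named in step 17 | C[C@]12C[C@H](c3ccc(OCOC)cc3OCOC)[C@@H]([C@@H](O)c3ccc4OC(C)(C)C=Cc4c3OCOC)[C@H]([C@@H]1[Si](C)(C)C)c1c(O2)c(C(C)=O)ccc1OCOC | intermediate
26 | bridged diketone, named in step 18 | C[C@]12C[C@H](c3ccc(OCOC)cc3OCOC)[C@@H](C(=O)c3ccc4OC(C)(C)C=Cc4c3OCOC)[C@H]([C@@H]1[Si](C)(C)C)c1c(O2)c(C(C)=O)ccc1OCOC | intermediate
27 | 2,4-dihydroxybenzaldehyde | O=Cc1ccc(O)cc1O | starting material
28 | 2,4-bis(methoxymethoxy)benzaldehyde | COCOc1ccc(C=O)c(OCOC)c1 | intermediate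
29 | bridged chalcone, named in step 20 | C[C@]12C[C@H](c3ccc(OCOC)cc3OCOC)[C@@H](C(=O)c3ccc4OC(C)(C)C=Cc4c3OCOC)[C@H]([C@@H]1[Si](C)(C)C)c1c(O2)c(C(=O)/C=C/c3ccc(OCOC)cc3OCOC)ccc1OCOC | intermediate
30 | hexakis(methoxymethyl) ether of the target with free 2-hydroxyl on ring A, named in step 21 | CC1=C[C@H](c2c(O)c(C(=O)/C=C/c3ccc(OCOC)cc3OCOC)ccc2OCOC)[C@H](C(=O)c2ccc3OC(C)(C)C=Cc3c2OCOC)[C@@H](c2ccc(OCOC)cc2OCOC)C1 | intermediate
31 | CNP0115975.1, named in step 22 | CC1=C[C@H](c2c(O)ccc(C(=O)/C=C/c3ccc(O)cc3O)c2O)[C@H](C(=O)c2ccc3c(c2O)C=CC(C)(C)O3)[C@@H](c2ccc(O)cc2O)C1 | target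

**Step count and risks**

Total step count: 22. Longest linear sequence: 13 steps (1, 2, 3, 4, 8, 11, 15, 16, 17, 18, 20, 21, 22).

Steps most likely to fail:

1. Step 17 (Proposed new method). The ortho-quinone methide may be lost by [1,5]-hydrogen shift to a 2-vinylphenol or by oligomerisation before the hindered, weakly nucleophilic vinylsilane adds, or a stepwise addition with ring A equatorial may erode the C3 configuration. The fallback uses known chemistry, sets out from 10, 19 and 28 and comes back at 31: the cyclohexene is built instead by the boron-templated Diels–Alder reaction of a 2'-hydroxychalcone with an aryl-substituted diene, which forms C3–C4 and C5–C6. Claisen–Schmidt condensation of 10 with 28 (KOH, EtOH) gives the dienophile (E)-3-[2,4-bis(methoxymethoxy)phenyl]-1-(5-hydroxy-2,2-dimethyl-2H-chromen-6-yl)prop-2-en-1-one F1. Aldehyde 19 is capped (NaH, MOMCl) to 3-acetyl-2,6-bis(methoxymethoxy)benzaldehyde F2. Wittig reaction of F2 with the ylide from (2-methylallyl)triphenylphosphonium chloride and KO-t-Bu, then iodine-catalysed alkene equilibration, gives the diene 1-{2,4-bis(methoxymethoxy)-3-[(1E)-3-methylbuta-1,3-dien-1-yl]phenyl}ethan-1-one F3. Condensation of F3 with 28 gives the diene chalcone (2E)-3-[2,4-bis(methoxymethoxy)phenyl]-1-{2,4-bis(methoxymethoxy)-3-[(1E)-3-methylbuta-1,3-dien-1-yl]phenyl}prop-2-en-1-one F4. F1 and F4 are combined with B(OPh)3 and an enantiopure VANOL-type biaryl diol (the enantiomer that leads to the 3S,4R,5S series), the borate of the 2'-hydroxychalcone reacting endo with the diene, to give the adduct (2E)-3-[2,4-bis(methoxymethoxy)phenyl]-1-{3-[(1S,5S,6R)-5-[2,4-bis(methoxymethoxy)phenyl]-6-(5-hydroxy-2,2-dimethyl-2H-chromene-6-carbonyl)-3-methylcyclohex-2-en-1-yl]-2,4-bis(methoxymethoxy)phenyl}prop-2-en-1-one F5. Removal of its six methoxymethyl groups under the conditions of step 22 leads to 31.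

2. Step 15. The C5 centre may discriminate poorly between the two faces of enolate 21 (aryl against CH2 group), and addition to the doubly ortho-substituted aldehyde may be slow enough for retro-aldol equilibration. The fallback sets out from 17 and 20 and comes back at 22: control of C4 is moved from the substrate to a chiral reagent. The enolate is formed with a diisopinocampheylboron triflate, (Ipc)2BOTf/i-Pr2NEt, in the enantiomer whose facial preference is matched with the 5S centre, so that the (Z)-enolate adds to 20 under reagent control through the same chair transition state. No new isolated compound arises (F0).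

3. Step 21. Fluoride attack at the hindered axial silicon may be slow, and under basic conditions the liberated chalcone phenoxide may close to the flavanone, or C4 may epimerise once the bridge is gone. The fallback sets out from 29 and comes back at 31: the ether oxygen is activated electrophilically instead. Treatment of 29 with Me3SiOTf/2,2'-bipyridyl (conditions of step 22) should silylate the bridging oxygen, the antiperiplanar C–Si bond assisting ionisation of C1–O and leaving as the silyl triflate (E1-type Peterson elimination), while the methoxymethyl ethers are exchanged in the same operation. Aqueous work-up then gives 31 directly, without 30 and with no new isolated compound (F0).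

**Further compounds**

F1 | step 17 | (E)-3-[2,4-bis(methoxymethoxy)phenyl]-1-(5-hydroxy-2,2-dimethyl-2H-chromen-6-yl)prop-2-en-1-one | COCOc1ccc(/C=C/C(=O)c2ccc3OC(C)(C)C=Cc3c2O)c(OCOC)c1
F2 | step 17 | 3-acetyl-2,6-bis(methoxymethoxy)benzaldehyde | CC(=O)c1ccc(OCOC)c(C=O)c1OCOC
F3 | step 17 | 1-{2,4-bis(methoxymethoxy)-3-[(1E)-3-methylbuta-1,3-dien-1-yl]phenyl}ethan-1-one | CC(=O)c1ccc(OCOC)c(/C=C/C(C)=C)c1OCOC
F4 | step 17 | (2E)-3-[2,4-bis(methoxymethoxy)phenyl]-1-{2,4-bis(methoxymethoxy)-3-[(1E)-3-methylbuta-1,3-dien-1-yl]phenyl}prop-2-en-1-one | COCOc1ccc(/C=C/C(=O)c2ccc(OCOC)c(/C=C/C(C)=C)c2OCOC)c(OCOC)c1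
F5 | step 17 | (2E)-3-[2,4-bis(methoxymethoxy)phenyl]-1-{3-[(1S,5S,6R)-5-[2,4-bis(methoxymethoxy)phenyl]-6-(5-hydroxy-2,2-dimethyl-2H-chromene-6-carbonyl)-3-methylcyclohex-2-en-1-yl]-2,4-bis(methoxymethoxy)phenyl}prop-2-en-1-one | CC1=C[C@H](c2c(OCOC)c(C(=O)/C=C/c3ccc(OCOC)cc3OCOC)ccc2OCOC)[C@H](C(=O)c2ccc3OC(C)(C)C=Cc3c2O)[C@@H](c2ccc(OCOC)cc2OCOC)C1
F0 | step 15 | none | none
F0 | step 21 | none | none
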